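**Numbering used below:** side chain C1=C2–C3(OH)(CH3)–C4–C5; ring A C6–C7–C8–C9(=O)–C10–C11; C8–C13(CH3)–C12(CH3)–C11 completes the bicyclo[2.2.2]octane (ring B = C8, C9, C10, C11, C12, C13); ring C C6–C11–C12–C14(OAc)–C15–C16(CH3).
A direct plan would make ring A first: a 4-methyl-δ-lactone would be alkylated twice to the quaternary lactone A1, the carbonyl group moved and the chain grown to the 4,4-disubstituted cyclohexenone A2 that carries a tigloyl ketone.
Its 2-silyloxydiene would close rings B and C by an intramolecular Diels–Alder reaction (bonds C8–C13 and C11–C12) to the C14 ketone A3, which would be reduced, acetylated and desilylated.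
Weak point 1, the second lactone enolate alkylation that sets quaternary C6: its facial bias would rest on a conformational argument for a tetrasubstituted enolate, and nothing in the substrate enforces it.
Weak point 2, the reduction of the lactone to a diol, oxidative relactonisation at the other end and a further alcohol oxidation: three redox steps would only move a carbonyl group, inside a linear run of eleven steps to a monocyclic precursor.
Weak point 3, the late reduction of the C14 ketone in the finished tricycle: both faces would be shielded, and the acetoxy stereocentre would be left to thermodynamic preference at a stage where failure costs the whole route.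

**Retrosynthetic overview of the new route**
- Key disconnection: bonds C6–C11 and C7–C8, formed together by an intramolecular Diels–Alder reaction of a ring B 2-silyloxycyclohexa-1,3-diene (C8=C9–C10=C11) with the unactivated alkene C6=C7, held on the three-atom tether C14–C15–C16 from C12. The step builds the one-carbon bridge C7 and quaternary C6, which rings A and C share.
- Ring order: ring B first (all six carbons from benzoic acid by Birch reductive methylation, which also gives C12 and C14), then rings C and A in the same step. The C9 oxygen comes from a bis-allylic oxidation; C13–CH3 and the diene arise together in a copper-catalysed desymmetrising conjugate methylation with enolate silylation.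
- The tether is joined convergently: rhodium-catalysed asymmetric 1,4-addition of an α-alkenylboronate (C1–C7 from (S)-linalool, C3 from the chiral pool) to a crotonyl ketone sets C16, and a CBS reduction sets C14 on an acyclic ketone.
- Design against the weak points: C6, C8 and C11 are fixed by the tether geometry, not by an enolate alkylation; C14 is set by reagent control before the core exists and carried as the final acetate; no carbonyl transposition is needed (13 steps, longest linear sequence 11).

Key step: step 12

Assumption: (S)-(+)-linalool is used as the single enantiomer (material of lower enantiomeric purity would be upgraded before use).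

**Route**

Step 1
Reactants: 1 (S)-(+)-linalool
Product: 2 (S)-linalool triethylsilyl ether
Conditions: TESOTf, 2,6-lutidine, CH2Cl2, −78 to 0 °C
Reagents that add atoms: triethylsilyl triflate CC[Si](CC)(CC)OS(=O)(=O)C(F)(F)F
Why: Silyl triflate silylation of a hindered tertiary alcohol, which leaves the C3 stereocentre (S, chiral pool) untouched.

Step 2
Reactants: 2 (S)-linalool triethylsilyl ether
Product: 3 (4S)-4-methyl-4-(triethylsilyloxy)hex-5-enal
Conditions: O3 (1.0 equiv, Sudan Red 7B as indicator), CH2Cl2/MeOH, −78 °C; then Me2S, −78 °C to rt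
Reagents that add atoms: ozone [O-][O+]=O
Why: Chemoselective ozonolysis of the electron-rich trisubstituted alkene beside the hindered, inductively deactivated vinyl group, with reductive work-up, so that the aldehyde carbon becomes C6.

Step 3
Reactants: 3 (4S)-4-methyl-4-(triethylsilyloxy)hex-5-enal
Product: 4 (3S)-3-methyl-3-(triethylsilyloxy)hept-1-en-6-yne
Conditions: dimethyl (1-diazo-2-oxopropyl)phosphonate, K2CO3, MeOH, 0 °C to rt
Reagents that add atoms: dimethyl (1-diazo-2-oxopropyl)phosphonate COP(=O)(OC)C(=[N+]=[N-])C(C)=O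
Why: Ohira–Bestmann alkynylation of the aldehyde under mild carbonate conditions, which adds C7 and tolerates the tertiary silyl ether.

Step 4
Reactants: 4 (3S)-3-methyl-3-(triethylsilyloxy)hept-1-en-6-yne
Product: 6 4,4,5,5-tetramethyl-2-[(5S)-5-methyl-5-(triethylsilyloxy)hepta-1,6-dien-2-yl]-1,3,2-dioxaborolane, via alkenylalane 5 (not isolated)
Conditions: NiCl2(dppp) (3 mol %), i-Bu2AlH (1.3 equiv), THF, 0 °C to rt; then MeOB(pin), rt to 70 °C
Reagents that add atoms: diisobutylaluminium hydride CC(C)C[AlH]CC(C)C (aluminium of intermediate 5 only); 2-methoxy-4,4,5,5-tetramethyl-1,3,2-dioxaborolane COB1OC(C)(C)C(C)(C)O1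
Why: Nickel-catalysed α-selective (Markovnikov) hydroalumination of a terminal alkyne, in which the bidentate phosphine places aluminium on the internal carbon C6, followed by aluminium-to-boron exchange; the hindered vinyl group reacts much more slowly.

Step 5
Reactants: 7 benzoic acid
Product: 9 1-methylcyclohexa-2,5-diene-1-carboxylic acid, via dilithium dianion 8 (not isolated)
Conditions: Li, NH3(l)/THF, −78 °C; then MeI, −78 °C; aq. HCl
Reagents that add atoms: lithium [Li] (lithium of intermediate 8 only); iodomethane CI
Why: Birch reductive alkylation, in which the carboxylate-stabilised cyclohexadienyl dianion is methylated at the ipso carbon and gives quaternary C12 (not yet stereogenic) with C14 as the carboxyl carbon.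

Step 6
Reactants: 9 1-methylcyclohexa-2,5-diene-1-carboxylic acid; 10 (E)-1-bromoprop-1-ene
Product: 14 (2E)-1-(1-methylcyclohexa-2,5-dien-1-yl)but-2-en-1-one, via lithium carboxylate 11 (not isolated), via (E)-prop-1-enyllithium 12 (not isolated), via dilithium gem-diolate 13 (not isolated)
Conditions: 9, n-BuLi (1.0 equiv), THF, −78 °C; 10, t-BuLi (2.0 equiv), Et2O, −78 °C; combine, −78 to 0 °C; inverse quench into aq. NH4Cl
Reagents that add atoms: n-butyllithium [Li]CCCC (lithium of intermediates 11 and 13 only); tert-butyllithium [Li]C(C)(C)C (lithium of intermediate 12 only)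
Why: Ketone synthesis by addition of an organolithium to a lithium carboxylate, whose gem-diolate cannot collapse before work-up so that no tertiary alcohol forms; the bromine–lithium exchange retains the E geometry of the alkene.

Step 7
Reactants: 14 (2E)-1-(1-methylcyclohexa-2,5-dien-1-yl)but-2-en-1-one; 6 4,4,5,5-tetramethyl-2-[(5S)-5-methyl-5-(triethylsilyloxy)hepta-1,6-dien-2-yl]-1,3,2-dioxaborolane
Product: 15 (3R,7S)-3,7-dimethyl-4-methylidene-1-(1-methylcyclohexa-2,5-dien-1-yl)-7-(triethylsilyloxy)non-8-en-1-one
Conditions: [Rh(OH)((S)-binap)]2 (3 mol %), KOH (0.5 equiv), dioxane/H2O 10:1, 40 °C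
Reagents that add atoms: none
Why: Rhodium-catalysed asymmetric 1,4-addition of an alkenylboronate to an (E)-enone (Hayashi–Miyaura reaction), in which the (S)-BINAP–rhodium alkenyl species adds to the α-Si face of the crotonyl ketone, the sense known for cyclohex-2-enone and (E)-configured acyclic acceptors, so that the alkenyl group enters on the Re face of C16 and gives 16R, while the unconjugated ring alkenes and the terminal alkenes stay inert.

Step 8
Reactants: 15 (3R,7S)-3,7-dimethyl-4-methylidene-1-(1-methylcyclohexa-2,5-dien-1-yl)-7-(triethylsilyloxy)non-8-en-1-one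
Product: 16 (1R,3R,7S)-3,7-dimethyl-4-methylidene-1-(1-methylcyclohexa-2,5-dien-1-yl)-7-(triethylsilyloxy)non-8-en-1-ol
Conditions: (S)-2-methyl-CBS-oxazaborolidine (0.3 equiv), catecholborane (2 equiv), toluene, −78 to −40 °C; aq. NaOH
Reagents that add atoms: none
Why: Corey–Bakshi–Shibata reduction of a ketone flanked by a quaternary carbon (large group) and a methylene group (small group), which with the (S)-catalyst should give the 14R carbinol in the sense known for tert-alkyl methyl ketones; catecholborane is chosen because it does not hydroborate the alkenes at this temperature.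

Step 9
Reactants: 16 (1R,3R,7S)-3,7-dimethyl-4-methylidene-1-(1-methylcyclohexa-2,5-dien-1-yl)-7-(triethylsilyloxy)non-8-en-1-ol
Product: 17 (1R,3R,7S)-3,7-dimethyl-4-methylidene-1-(1-methylcyclohexa-2,5-dien-1-yl)-7-(triethylsilyloxy)non-8-en-1-yl acetate
Conditions: Ac2O, DMAP, pyridine, CH2Cl2, rt
Reagents that add atoms: acetic anhydride CC(=O)OC(C)=O
Why: DMAP-catalysed acylation of the only free hydroxyl group with retention at C14, which installs the acetate of the target so that no later protecting-group exchange is needed.

Step 10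
Reactants: 17 (1R,3R,7S)-3,7-dimethyl-4-methylidene-1-(1-methylcyclohexa-2,5-dien-1-yl)-7-(triethylsilyloxy)non-8-en-1-yl acetate
Product: 18 (1R,3R,7S)-3,7-dimethyl-4-methylidene-1-(1-methyl-4-oxocyclohexa-2,5-dien-1-yl)-7-(triethylsilyloxy)non-8-en-1-yl acetate
Conditions: (C5H5NH)2Cr2O7, t-BuOOH, Celite, benzene, 10 °C to rt
Reagents that add atoms: tert-butyl hydroperoxide CC(C)(C)OO
Why: Chromium-mediated peroxide oxidation of the doubly allylic CH2 group of a 3,3-disubstituted cyclohexa-1,4-diene to the cross-conjugated dienone, a known reaction of such dienes in which t-BuOOH is the terminal oxidant and chromium stays hexavalent; the C9–H bonds are much weaker than the singly allylic C–H bonds at C5 and C16, and quaternary C12 blocks aromatisation.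

Step 11
Reactants: 18 (1R,3R,7S)-3,7-dimethyl-4-methylidene-1-(1-methyl-4-oxocyclohexa-2,5-dien-1-yl)-7-(triethylsilyloxy)non-8-en-1-yl acetate
Product: 20 (1R,3R,7S)-1-[(1R,6R)-4-(tert-butyldimethylsilyloxy)-1,6-dimethylcyclohexa-2,4-dien-1-yl]-3,7-dimethyl-4-methylidene-7-(triethylsilyloxy)non-8-en-1-yl acetate, via methylzinc enolate 19 (not isolated)
Conditions: Cu(OTf)2 (5 mol %), O,O′-[(S)-1,1′-binaphthalene-2,2′-diyl] N,N-bis[(R)-1-phenylethyl]phosphoramidite (10 mol %), Me2Zn (2 equiv), toluene, −30 to −10 °C; then TBSOTf, −10 to 0 °C; filtration through basic alumina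
Reagents that add atoms: dimethylzinc C[Zn]C; tert-butyldimethylsilyl triflate CC(C)(C)[Si](C)(C)OS(=O)(=O)C(F)(F)F
Why: Copper-catalysed enantioselective conjugate addition of a dialkylzinc to a 4,4-disubstituted cyclohexa-2,5-dienone (a known desymmetrisation) followed by O-silylation of the zinc enolate: the methyl group should enter anti to the bulky C14 substituent on C12, so the C12 and C13 methyl groups become cis; the ligand, the antipode that turns cyclohex-2-enone into (S)-3-alkylcyclohexanones, should select the arm C8=C13, whose unhindered face is its preferred α-Si face, which makes C12 stereogenic (12R,13R); and trapping on oxygen gives the C8=C9–C10=C11 diene directly.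

Step 12
Reactants: 20 (1R,3R,7S)-1-[(1R,6R)-4-(tert-butyldimethylsilyloxy)-1,6-dimethylcyclohexa-2,4-dien-1-yl]-3,7-dimethyl-4-methylidene-7-(triethylsilyloxy)non-8-en-1-yl acetate
Product: 21 tricyclic adduct (C9 tert-butyldimethylsilyl enol ether on C9=C10; C14 acetate; C3 triethylsilyl ether; C3, C6, C8, C11, C12, C13, C14, C16 as in the target)
Conditions: toluene (0.01 M), BHT (cat.), Et3N (cat.), sealed tube, 200 °C
Reagents that add atoms: none
Why: Thermal, concerted but asynchronous intramolecular Diels–Alder reaction between the 2-silyloxycyclohexa-1,3-diene (C8=C9–C10=C11) and the unactivated 1,1-disubstituted alkene C6=C7; the closest known reaction type is the thermal intramolecular cycloaddition of 5-alkenylcyclohexa-1,3-dienes and their 2-silyloxy derivatives to unactivated alkenes, which gives this same tricyclo[5.3.1.0(3,8)]undecane ring system. Bond C6–C11 closes ring C as a six-membered ring in the fused mode (three-atom tether C14–C15–C16 from C12, the sp3 carbon next to diene terminus C11), and bond C7–C8 closes ring A in the bridged mode, which completes the bicyclo[2.2.2]octene. C8 and C11 are controlled by C12, because the tether can deliver the alkene only to the diene face that carries C14, opposite to the C12 and C13 methyl groups; C6 is controlled by the tether as well, since C16 must stay on the C12 side, which turns the C5 chain under the diene towards C9=C10 and C7 towards C8, so no second diastereomer is geometrically possible (acetate equatorial and C16 methyl axial in the chair-like tether). Regiochemistry is secured by ring size, since the crossed mode would need a seven-membered ring, and it agrees with the polarity of the diene, whose nucleophilic terminus C8 meets the unsubstituted carbon C7. The step needs chemoselectivity for C6=C7 over the C1=C2 vinyl group, which hangs seven atoms from C12 and would have to close a ten-membered ring, and it needs the cycloaddition to outrun [1,5]-hydrogen shifts of the diene, which quaternary C12 limits to the single C13–H and which are expected to be slow at this temperature. The adduct keeps C9 masked as the silyl enol ether on C9=C10, so the ketone can be set free without touching any epimerisable centre.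

Step 13
Reactants: 21 tricyclic adduct
Product: 22 CNP0281208.1 (target)
Conditions: HF·pyridine, pyridine, THF, 0 °C to rt
Reagents that add atoms: none
Why: Global desilylation, in which the silyl enol ether gives the C9 ketone by protonation at non-stereogenic C10 (bridgehead C8 cannot epimerise), the tertiary triethylsilyl ether gives the C3 alcohol by Si–O cleavage with retention, and the acetate is inert to buffered HF.

**Compound list**
1 | (S)-(+)-linalool, (3S)-3,7-dimethylocta-1,6-dien-3-ol | C=C[C@@](C)(O)CCC=C(C)C | starting material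
2 | (S)-linalool triethylsilyl ether, triethyl{[(3S)-3,7-dimethylocta-1,6-dien-3-yl]oxy}silane | C=C[C@@](C)(O[Si](CC)(CC)CC)CCC=C(C)C | intermediate
3 | (4S)-4-methyl-4-(triethylsilyloxy)hex-5-enal | C=C[C@@](C)(O[Si](CC)(CC)CC)CCC=O | intermediate
4 | (3S)-3-methyl-3-(triethylsilyloxy)hept-1-en-6-yne | C=C[C@@](C)(O[Si](CC)(CC)CC)CCC#C | intermediate
5 | diisobutyl[(5S)-5-methyl-5-(triethylsilyloxy)hepta-1,6-dien-2-yl]alane | C=C[C@@](C)(O[Si](CC)(CC)CC)CCC(=C)[Al](CC(C)C)CC(C)C | intermediate
6 | 4,4,5,5-tetramethyl-2-[(5S)-5-methyl-5-(triethylsilyloxy)hepta-1,6-dien-2-yl]-1,3,2-dioxaborolane | C=C[C@@](C)(O[Si](CC)(CC)CC)CCC(=C)B1OC(C)(C)C(C)(C)O1 | intermediate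
7 | benzoic acid | OC(=O)c1ccccc1 | starting material
8 | dilithium (cyclohexa-2,5-dien-1-ylidene)methanediolate | [Li+].[Li+].[O-]C([O-])=C1C=CCC=C1 | intermediate
9 | 1-methylcyclohexa-2,5-diene-1-carboxylic acid | CC1(C(=O)O)C=CCC=C1 | intermediate
10 | (E)-1-bromoprop-1-ene | C/C=C/Br | starting material
11 | lithium 1-methylcyclohexa-2,5-diene-1-carboxylate | [Li+].[O-]C(=O)C1(C)C=CCC=C1 | intermediate
12 | (E)-prop-1-enyllithium | C/C=C/[Li] | intermediate
13 | dilithium (2E)-1-(1-methylcyclohexa-2,5-dien-1-yl)but-2-ene-1,1-diolate | [Li+].[Li+].[O-]C([O-])(/C=C/C)C1(C)C=CCC=C1 | intermediate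
14 | (2E)-1-(1-methylcyclohexa-2,5-dien-1-yl)but-2-en-1-one | C/C=C/C(=O)C1(C)C=CCC=C1 | intermediate
15 | (3R,7S)-3,7-dimethyl-4-methylidene-1-(1-methylcyclohexa-2,5-dien-1-yl)-7-(triethylsilyloxy)non-8-en-1-one | C=C[C@@](C)(O[Si](CC)(CC)CC)CCC(=C)[C@H](C)CC(=O)C1(C)C=CCC=C1 | intermediate
16 | (1R,3R,7S)-3,7-dimethyl-4-methylidene-1-(1-methylcyclohexa-2,5-dien-1-yl)-7-(triethylsilyloxy)non-8-en-1-ol | C=C[C@@](C)(O[Si](CC)(CC)CC)CCC(=C)[C@H](C)C[C@@H](O)C1(C)C=CCC=C1 | intermediate
17 | (1R,3R,7S)-3,7-dimethyl-4-methylidene-1-(1-methylcyclohexa-2,5-dien-1-yl)-7-(triethylsilyloxy)non-8-en-1-yl acetate | C=C[C@@](C)(O[Si](CC)(CC)CC)CCC(=C)[C@H](C)C[C@@H](OC(C)=O)C1(C)C=CCC=C1 | intermediate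
18 | (1R,3R,7S)-3,7-dimethyl-4-methylidene-1-(1-methyl-4-oxocyclohexa-2,5-dien-1-yl)-7-(triethylsilyloxy)non-8-en-1-yl acetate | C=C[C@@](C)(O[Si](CC)(CC)CC)CCC(=C)[C@H](C)C[C@@H](OC(C)=O)C1(C)C=CC(=O)C=C1 | intermediate
19 | methylzinc enolate of the conjugate adduct (O–ZnCH3 on C9; C8=C9 and C10=C11; 12R,13R) | C=C[C@@](C)(O[Si](CC)(CC)CC)CCC(=C)[C@H](C)C[C@@H](OC(C)=O)[C@]1(C)C=CC(O[Zn]C)=C[C@H]1C | intermediate
20 | (1R,3R,7S)-1-[(1R,6R)-4-(tert-butyldimethylsilyloxy)-1,6-dimethylcyclohexa-2,4-dien-1-yl]-3,7-dimethyl-4-methylidene-7-(triethylsilyloxy)non-8-en-1-yl acetate | C=C[C@@](C)(O[Si](CC)(CC)CC)CCC(=C)[C@H](C)C[C@@H](OC(C)=O)[C@]1(C)C=CC(O[Si](C)(C)C(C)(C)C)=C[C@H]1C | intermediate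
21 | tricyclic adduct: C9 tert-butyldimethylsilyl enol ether (C9=C10), C14 acetate, C3 triethylsilyl ether, stereocentres as in the target | C=C[C@@](C)(O[Si](CC)(CC)CC)CC[C@@]12C[C@H]3C(O[Si](C)(C)C(C)(C)C)=C[C@@H]1[C@](C)([C@@H]3C)[C@H](OC(C)=O)C[C@H]2C | intermediate
22 | CNP0281208.1 | C=C[C@@](C)(O)CC[C@@]12C[C@H]3C(=O)C[C@@H]1[C@](C)([C@@H]3C)[C@H](OC(C)=O)C[C@H]2C | target

**Step count and risks**

Total step count: 13. Longest linear sequence: 11 steps (steps 1–4 and 7–13, from (S)-linalool); the ring branch (steps 5 and 6) joins at step 7.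

Steps most likely to fail:

1. Step 12 (key step). The cycloaddition of an unactivated, 1,1-disubstituted alkene at a congested diene terminus may be too slow, so that hydrogen shifts or decomposition of the silyloxydiene take over. Fallback: the two bonds are made one after the other by a radical and a polar step, setting out from dienone 18 and returning at target 22. The copper-catalysed methylation of step 11, quenched with aqueous NH4Cl instead of the silyl triflate, would give the enone F1. m-CPBA would epoxidise the electron-rich 1,1-disubstituted alkene to the epoxide F2. Cp2TiCl (trivalent titanium, from Cp2TiCl2 and Zn) would open the epoxide to the tertiary C6 radical, which adds 6-exo to C11 of the enone and gives the hydroxymethyl ketone F3 (bond C6–C11, ring C; only the C6 epimer with C7 cis to C8 can go on). I2/PPh3/imidazole would give the iodide F4. KN(SiMe3)2 would close bond C7–C8 by intramolecular enolate alkylation to the tricyclic ketone F5, the triethylsilyl ether of the target, and HF·pyridine would give 22.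

2. Step 11. The selection between the two enone arms is a diastereotopic choice next to the C14 stereocentre and may be eroded by a mismatch between ligand and substrate; the hindered dienone may also react sluggishly with Me2Zn. Fallback: the methylation is moved in front of the C14 reduction, so that the arm choice becomes enantiotopic apart from the remote C16 centre, setting out from ketone 15 and returning at silyloxydiene 20. The oxidation of step 10 applied to 15 would give the dienone ketone F6; the methylation and silylation of step 11 would give the silyloxydiene ketone F7; CBS reduction with catecholborane, which the silyl dienol ether tolerates, would give the alcohol F8; acetylation would give 20. The facial bias then rests on the branched acyl group on C12 and would have to be checked.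

3. Step 10. The radical oxidation may also attack the allylic C–H bonds at C5 and C16, or the cyclohexadienyl radical may lose the C12 side chain with aromatisation. Fallback: a polar oxygenation in place of the radical one, setting out from alcohol 16 and returning at dienone 18. n-BuLi/KOt-Bu (2.2 equiv) would remove the O–H and then the doubly allylic C9–H proton; B(OMe)3 followed by H2O2/NaOH would give the diol F9; MnO2 would oxidise only the doubly allylic alcohol to the hydroxy dienone F10; acetylation as in step 9 would give 18.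

Further compounds
F1 | step 12 | (1R,3R,7S)-1-[(1S,6R)-1,6-dimethyl-4-oxocyclohex-2-en-1-yl]-3,7-dimethyl-4-methylidene-7-(triethylsilyloxy)non-8-en-1-yl acetate | C=C[C@@](C)(O[Si](CC)(CC)CC)CCC(=C)[C@H](C)C[C@@H](OC(C)=O)[C@]1(C)C=CC(=O)C[C@H]1C
F2 | step 12 | epoxide of F1 at C6–C7 (spiro oxirane, both epimers at C6) | C=C[C@@](C)(O[Si](CC)(CC)CC)CCC1(CO1)[C@H](C)C[C@@H](OC(C)=O)[C@]2(C)C=CC(=O)C[C@H]2C
F3 | step 12 | bicyclic hydroxymethyl ketone (rings B and C closed through C6–C11; C7 as CH2OH on C6; C9 ketone; other centres as in the target) | C=C[C@@](C)(O[Si](CC)(CC)CC)CC[C@]1(CO)[C@H](C)C[C@@H](OC(C)=O)[C@@]2(C)[C@H](C)CC(=O)C[C@@H]12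
F4 | step 12 | iodide of F3 (C7 as CH2I) | C=C[C@@](C)(O[Si](CC)(CC)CC)CC[C@]1(CI)[C@H](C)C[C@@H](OC(C)=O)[C@@]2(C)[C@H](C)CC(=O)C[C@@H]12
F5 | step 12 | C3 triethylsilyl ether of the target | C=C[C@@](C)(O[Si](CC)(CC)CC)CC[C@@]12C[C@H]3C(=O)C[C@@H]1[C@](C)([C@@H]3C)[C@H](OC(C)=O)C[C@H]2C
F6 | step 11 | (3R,7S)-3,7-dimethyl-4-methylidene-1-(1-methyl-4-oxocyclohexa-2,5-dien-1-yl)-7-(triethylsilyloxy)non-8-en-1-one | C=C[C@@](C)(O[Si](CC)(CC)CC)CCC(=C)[C@H](C)CC(=O)C1(C)C=CC(=O)C=C1
F7 | step 11 | (3R,7S)-1-[(1R,6R)-4-(tert-butyldimethylsilyloxy)-1,6-dimethylcyclohexa-2,4-dien-1-yl]-3,7-dimethyl-4-methylidene-7-(triethylsilyloxy)non-8-en-1-one | C=C[C@@](C)(O[Si](CC)(CC)CC)CCC(=C)[C@H](C)CC(=O)[C@]1(C)C=CC(O[Si](C)(C)C(C)(C)C)=C[C@H]1C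
F8 | step 11 | (1R,3R,7S)-1-[(1R,6R)-4-(tert-butyldimethylsilyloxy)-1,6-dimethylcyclohexa-2,4-dien-1-yl]-3,7-dimethyl-4-methylidene-7-(triethylsilyloxy)non-8-en-1-ol | C=C[C@@](C)(O[Si](CC)(CC)CC)CCC(=C)[C@H](C)C[C@@H](O)[C@]1(C)C=CC(O[Si](C)(C)C(C)(C)C)=C[C@H]1C
F9 | step 10 | (1R,3R,7S)-1-(4-hydroxy-1-methylcyclohexa-2,5-dien-1-yl)-3,7-dimethyl-4-methylidene-7-(triethylsilyloxy)non-8-en-1-ol (cis and trans ring isomers) | C=C[C@@](C)(O[Si](CC)(CC)CC)CCC(=C)[C@H](C)C[C@@H](O)C1(C)C=CC(O)C=C1
F10 | step 10 | 4-[(1R,3R,7S)-1-hydroxy-3,7-dimethyl-4-methylidene-7-(triethylsilyloxy)non-8-en-1-yl]-4-methylcyclohexa-2,5-dien-1-one | C=C[C@@](C)(O[Si](CC)(CC)CC)CCC(=C)[C@H](C)C[C@@H](O)C1(C)C=CC(=O)C=C1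
A1 | direct plan | (3S,4R)-3-[(3S)-3-(tert-butyldimethylsilyloxy)-3-methylpent-4-en-1-yl]-4-methyl-3-[2-(2-methyl-1,3-dioxolan-2-yl)ethyl]tetrahydro-2H-pyran-2-one | C=C[C@@](C)(O[Si](C)(C)C(C)(C)C)CC[C@@]1(CCC2(C)OCCO2)C(=O)OCC[C@H]1C
A2 | direct plan | (4S)-4-[(3S)-3-(tert-butyldimethylsilyloxy)-3-methylpent-4-en-1-yl]-4-[(2R,5E)-5-methyl-4-oxohept-5-en-2-yl]cyclohex-2-en-1-one | C=C[C@@](C)(O[Si](C)(C)C(C)(C)C)CC[C@@]1(C=CC(=O)CC1)[C@H](C)CC(=O)/C(C)=C/C
A3 | direct plan | tricyclic C14 ketone with C9 tert-butyldimethylsilyl enol ether and C3 tert-butyldimethylsilyl ether | C=C[C@@](C)(O[Si](C)(C)C(C)(C)C)CC[C@@]12C[C@H]3C(O[Si](C)(C)C(C)(C)C)=C[C@@H]1[C@](C)([C@@H]3C)C(=O)C[C@H]2C
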